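**Plan**

- Locants are those of the bicyclo[3.3.1]nonane name of 23 (C1 bridgehead next to C8Me2, C2 ketone, C3 aroyl carbon, C4 enol carbon, C5 bridgehead next to C6H2, C7 geranyl carbon, C9 bridging ketone); geranyl = (2E)-3,7-dimethylocta-2,6-dien-1-yl, prenyl = 3-methylbut-2-en-1-yl, TIPS = triisopropylsilyl.
- Retrosynthesis: after the two aryl silyl ethers, C1–C9 and C3–C4 are cut together, which opens ring B (C1–C9–C5–C6–C7–C8) and ring A (C1–C2–C3–C4–C5–C9) at once and leaves the acyclic 1,3-diketone/prenylmalonate 20. Then C3–C(aroyl), C5–prenyl, C5–C6, C2–C3, C1–prenyl and C7–geranyl are cut back to 3,3-dimethylglutaric anhydride (C2, C1, C8, C7, C6).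
- Enabling feature: ring A is an acylphloroglucinol-type ring in which acyl-level carbons (C2, C4, C9) alternate with carbanion-level carbons (C1, C3, C5). It divides into a malonyl unit (C4–C5–C9, two ester carbons on quaternary C5) and a 1,3-diketone unit (C1–C2–C3) whose 1,3-dianion is nucleophilic at C1 and C3. The C6–C7–C8 tether makes the first acylation a six-membered closure.
- Forward: the chain is assembled on a temporary δ-lactone ring (opened by MeLi); one operation then closes ring B and ring A in that order; desilylation ends the route.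
- Stereochemistry: C7 comes from an Evans alkylation with (S)-4-benzyl-oxazolidinone; C1 and C5 are set in the key step under control of C7 (chair closure with geranyl and both prenyl groups equatorial).

Key step: step 13

Remark: the carbon that becomes C1 is formed in step 5 as a mixture of epimers and is written without a descriptor in 10, 11, 12, 14, 15 and 20; this has no consequence, because step 13 turns it into an enolate carbon. The descriptor of the C7 carbon changes from S (6 to 12) to R (from 14 on) only through CIP priorities.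

**Step 1**
Reactants: 1 3,3-dimethylglutaric anhydride; 2 (S)-4-benzyl-1,3-oxazolidin-2-one
Product: 3 5-[(4S)-4-benzyl-2-oxo-1,3-oxazolidin-3-yl]-3,3-dimethyl-5-oxopentanoic acid
Conditions: 2, n-BuLi, THF, −78 °C; then 1, −78 → 0 °C; aq. HCl work-up
Reagents that add atoms: none
Why: N-acylation of the lithiated oxazolidinone by ring opening of the symmetrical cyclic anhydride should give one imide acid with the two carboxyl ends differentiated.

**Step 2**
Reactants: 3 imide acid
Product: 4 methyl 5-[(4S)-4-benzyl-2-oxo-1,3-oxazolidin-3-yl]-3,3-dimethyl-5-oxopentanoate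
Conditions: MeI, K2CO3, DMF, rt
Reagents that add atoms: iodomethane, CI
Why: SN2 O-methylation of the potassium carboxylate (esterification) masks the acid, so that only the imide is enolised in the next step.

**Step 3**
Reactants: 4 imide ester; 5 geranyl bromide ((2E)-1-bromo-3,7-dimethylocta-2,6-diene)
Product: 6 methyl (4S,6E)-4-[(4S)-4-benzyl-2-oxo-1,3-oxazolidine-3-carbonyl]-3,3,7,11-tetramethyldodeca-6,10-dienoate
Conditions: NaN(SiMe3)2 (1.05 equiv), THF, −78 °C; then 5, −78 → −40 °C
Reagents that add atoms: none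
Why: Evans asymmetric alkylation: the chelated Z-sodium enolate of the imide should be alkylated by the allylic bromide on the face opposite to the benzyl group, which sets the future C7 centre (4S here), while the less acidic ester is not enolised.

**Step 4**
Reactants: 6 alkylated imide
Product: 8 (5S)-5-geranyl-4,4-dimethyloxan-2-one, via hydroxy ester 7 (not isolated)
Conditions: LiBH4, MeOH (1 equiv), Et2O, 0 °C; then pyridinium p-toluenesulfonate (cat.), CH2Cl2, rt
Reagents that add atoms: none
Why: Reductive cleavage of the N-acyl oxazolidinone frees the auxiliary and the primary alcohol, which should lactonise onto the methyl ester (gem-dimethyl effect) to a temporary ring that keeps the two chain ends distinct.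

**Step 5**
Reactants: 8 lactone; 9 prenyl bromide (1-bromo-3-methylbut-2-ene)
Product: 10 (5S)-5-geranyl-4,4-dimethyl-3-prenyloxan-2-one (C-3 epimers)
Conditions: LiN(i-Pr)2 (1.1 equiv), THF, −78 °C; then 9, DMPU, −78 → −30 °C
Reagents that add atoms: none
Why: Lactone enolate alkylation at the only α-position with a reactive allylic bromide installs the prenyl group of the future C1; the configuration formed there is irrelevant.

**Step 6**
Reactants: 10 prenyl lactone
Product: 11 (5S,7E)-5-(hydroxymethyl)-4,4,8,12-tetramethyl-3-prenyltrideca-7,11-dien-2-one (in equilibrium with its cyclic hemiketal)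
Conditions: MeLi (1.05 equiv), THF, −78 °C; AcOH quench at −78 °C
Reagents that add atoms: methyllithium, [Li]C
Why: Single addition of MeLi to a lactone: the lithium hemiketal is stable at −78 °C and should collapse on quench to the δ-hydroxy methyl ketone, which opens the helper ring and brings in C3.

**Step 7**
Reactants: 11 hydroxy ketone
Product: 12 (5S,7E)-5-(iodomethyl)-4,4,8,12-tetramethyl-3-prenyltrideca-7,11-dien-2-one
Conditions: I2, PPh3, imidazole, CH2Cl2, 0 °C → rt
Reagents that add atoms: iodine, II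
Why: Appel iodination of the primary alcohol should drain the hydroxy ketone/hemiketal equilibrium through the open form.

**Step 8**
Reactants: 12 iodo ketone; 13 dimethyl malonate
Product: 14 dimethyl 2-[(2R,4E)-5,9-dimethyl-2-(2-methyl-4-oxo-3-prenylpentan-2-yl)deca-4,8-dien-1-yl]propanedioate
Conditions: 13 (3 equiv), NaH, THF/DMF, 0 °C; then 12, 60 °C
Reagents that add atoms: none
Why: Malonic ester alkylation (SN2) with a soft, weakly basic carbanion that should not enolise the ketone.

**Step 9**
Reactants: 14 malonate; 9 prenyl bromide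
Product: 15 dimethyl 2-[(2R,4E)-5,9-dimethyl-2-(2-methyl-4-oxo-3-prenylpentan-2-yl)deca-4,8-dien-1-yl]-2-prenylpropanedioate
Conditions: NaH (1.05 equiv), THF/DMF, 0 °C; then 9, rt
Reagents that add atoms: none
Why: Second malonate alkylation with a reactive allylic bromide creates the quaternary carbon (future C5) that carries the two ester carbons destined to become C9 and C4.

**Step 10**
Reactants: 16 3,4-dihydroxybenzoic acid
Product: 18 3,4-bis(triisopropylsilyloxy)benzoic acid, via tris-silyl compound 17 (not isolated)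
Conditions: i-Pr3SiCl (3.3 equiv), imidazole, DMF, 40 °C; then AcOH/THF/H2O, rt
Reagents that add atoms: chlorotriisopropylsilane, CC(C)[Si](Cl)(C(C)C)C(C)C
Why: Persilylation followed by selective hydrolysis of the far more labile silyl ester should give the acid with base-stable, fluoride-labile protection of the catechol.

**Step 11**
Reactants: 18 bis-silyl acid
Product: 19 3,4-bis(triisopropylsilyloxy)benzoyl chloride
Conditions: (COCl)2, DMF (cat.), CH2Cl2, 0 °C → rt; used crude
Reagents that add atoms: oxalyl chloride, O=C(Cl)C(Cl)=O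
Why: DMF-catalysed acid chloride formation under conditions that leave aryl silyl ethers intact.

**Step 12**
Reactants: 15 methyl ketone; 19 aroyl chloride
Product: 20 dimethyl 2-[(2R,4E)-2-{6-[3,4-bis(triisopropylsilyloxy)phenyl]-2-methyl-4,6-dioxo-3-prenylhexan-2-yl}-5,9-dimethyldeca-4,8-dien-1-yl]-2-prenylpropanedioate
Conditions: MgBr2·OEt2 (3 equiv), i-Pr2NEt (3 equiv), CH2Cl2, rt; aq. HCl work-up
Reagents that add atoms: none
Why: Crossed Claisen C-acylation under soft enolisation: the magnesium enolate should form on the unhindered methyl side, and the product is held as a magnesium diketonate, which stops further acylation and spares the malonate esters.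

**Step 13**
Reactants: 20 acyclic 1,3-diketone/prenylmalonate
Product: 22 (1S,5S,7R)-3-[3,4-bis(triisopropylsilyloxy)benzoyl]-7-geranyl-4-hydroxy-8,8-dimethyl-1,5-diprenylbicyclo[3.3.1]non-3-ene-2,9-dione, via monocyclic diketone ester 21 (not isolated)
Conditions: LiN(i-Pr)2 (3.3 equiv), THF, −78 → 0 °C; then 45 °C; aq. HCl quench
Reagents that add atoms: none
Why: Proposed new method: LiN(i-Pr)2 should convert the 1,3-diketone into its 1,3-dianion (first at C3, then at the only γ-carbon, C1); the hard γ-carbanion acylates at C1 with one malonate ester carbon (C9), and the remaining diketonate carbon C3 then acylates with the second ester carbon (C4), each with loss of methoxide, the closest known reactions being the ester acylation of 1,3-diketone dianions to 1,3,5-triketones and the Dieckmann closure of bicyclo[3.3.1]nonanetriones. Ring B (C1–C9–C5–C6–C7–C8) closes first by a 6-(enolexo)-exo-trig Dieckmann-type attack, and ring A (C1–C2–C3–C4–C5–C9) second by a 6-(enolendo)-exo-trig Claisen attack. C1 and C5 are set in the first closure by the C7 centre: in the chair the geranyl group and both prenyl groups sit equatorial, so the diketonate arm on C1 and the spectator ester on C5 become 1,3-diaxial and trans to geranyl, helped by a lithium bridge between the enolate oxygen and the spectator ester carbonyl. The step needs regioselective γ-deprotonation, which is secured because the aryl side of the diketone carries no hydrogen, and it needs the cis-diaxial arrangement, which is the only one that can close ring A. The resulting 2-acyl-1,3-dione leaves the equilibria as its stabilised enolate, which should protect the non-enolisable C1–C9–C5 array against retro-Claisen cleavage by the methoxide released.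

**Step 14**
Reactants: 22 bis-silyl ether
Product: 23 oblongifolin B, (1S,5S,7R)-3-(3,4-dihydroxybenzoyl)-7-geranyl-4-hydroxy-8,8-dimethyl-1,5-diprenylbicyclo[3.3.1]non-3-ene-2,9-dione
Conditions: Bu4NF, AcOH, THF, 0 °C → rt
Reagents that add atoms: none
Why: Fluoride-induced cleavage of the two aryl silyl ethers, buffered with acetic acid so that the acid-sensitive prenyl groups and the base-sensitive catechol should survive.

**Compound list**

1 | 3,3-dimethylglutaric anhydride (4,4-dimethyloxane-2,6-dione) | CC1(C)CC(=O)OC(=O)C1 | starting material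
2 | (S)-4-benzyl-1,3-oxazolidin-2-one | O=C1N[C@@H](Cc2ccccc2)CO1 | starting material
3 | 5-[(4S)-4-benzyl-2-oxo-1,3-oxazolidin-3-yl]-3,3-dimethyl-5-oxopentanoic acid | OC(=O)CC(C)(C)CC(=O)N1C(=O)OC[C@@H]1Cc1ccccc1 | intermediate
4 | methyl 5-[(4S)-4-benzyl-2-oxo-1,3-oxazolidin-3-yl]-3,3-dimethyl-5-oxopentanoate | COC(=O)CC(C)(C)CC(=O)N1C(=O)OC[C@@H]1Cc1ccccc1 | intermediate
5 | geranyl bromide, (2E)-1-bromo-3,7-dimethylocta-2,6-diene | CC(C)=CCC/C(C)=C/CBr | starting material
6 | methyl (4S,6E)-4-[(4S)-4-benzyl-2-oxo-1,3-oxazolidine-3-carbonyl]-3,3,7,11-tetramethyldodeca-6,10-dienoate | CC(C)=CCC/C(C)=C/C[C@@H](C(C)(C)CC(=O)OC)C(=O)N1C(=O)OC[C@@H]1Cc1ccccc1 | intermediate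
7 | methyl (4S,6E)-4-(hydroxymethyl)-3,3,7,11-tetramethyldodeca-6,10-dienoate | CC(C)=CCC/C(C)=C/C[C@@H](C(C)(C)CC(=O)OC)CO | intermediate (not isolated)
8 | (5S)-5-[(2E)-3,7-dimethylocta-2,6-dien-1-yl]-4,4-dimethyloxan-2-one | CC(C)=CCC/C(C)=C/C[C@@H]1COC(=O)CC1(C)C | intermediate
9 | prenyl bromide, 1-bromo-3-methylbut-2-ene | CC(C)=CCBr | starting material
10 | (5S)-5-[(2E)-3,7-dimethylocta-2,6-dien-1-yl]-4,4-dimethyl-3-(3-methylbut-2-en-1-yl)oxan-2-one (C-3 epimers) | CC(C)=CCC/C(C)=C/C[C@@H]1COC(=O)C(CC=C(C)C)C1(C)C | intermediate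
11 | (5S,7E)-5-(hydroxymethyl)-4,4,8,12-tetramethyl-3-(3-methylbut-2-en-1-yl)trideca-7,11-dien-2-one | CC(C)=CCC/C(C)=C/C[C@@H](C(C)(C)C(CC=C(C)C)C(C)=O)CO | intermediate
12 | (5S,7E)-5-(iodomethyl)-4,4,8,12-tetramethyl-3-(3-methylbut-2-en-1-yl)trideca-7,11-dien-2-one | CC(C)=CCC/C(C)=C/C[C@@H](C(C)(C)C(CC=C(C)C)C(C)=O)CI | intermediate
13 | dimethyl malonate | COC(=O)CC(=O)OC | starting material
14 | dimethyl 2-[(2R,4E)-5,9-dimethyl-2-(2-methyl-4-oxo-3-prenylpentan-2-yl)deca-4,8-dien-1-yl]propanedioate | CC(C)=CCC/C(C)=C/C[C@@H](C(C)(C)C(CC=C(C)C)C(C)=O)CC(C(=O)OC)C(=O)OC | intermediate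
15 | dimethyl 2-[(2R,4E)-5,9-dimethyl-2-(2-methyl-4-oxo-3-prenylpentan-2-yl)deca-4,8-dien-1-yl]-2-prenylpropanedioate | CC(C)=CCC/C(C)=C/C[C@@H](C(C)(C)C(CC=C(C)C)C(C)=O)CC(CC=C(C)C)(C(=O)OC)C(=O)OC | intermediate
16 | 3,4-dihydroxybenzoic acid | OC(=O)c1ccc(O)c(O)c1 | starting material
17 | triisopropylsilyl 3,4-bis(triisopropylsilyloxy)benzoate | CC(C)[Si](C(C)C)(C(C)C)OC(=O)c1ccc(O[Si](C(C)C)(C(C)C)C(C)C)c(O[Si](C(C)C)(C(C)C)C(C)C)c1 | intermediate (not isolated)
18 | 3,4-bis(triisopropylsilyloxy)benzoic acid | OC(=O)c1ccc(O[Si](C(C)C)(C(C)C)C(C)C)c(O[Si](C(C)C)(C(C)C)C(C)C)c1 | intermediate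
19 | 3,4-bis(triisopropylsilyloxy)benzoyl chloride | ClC(=O)c1ccc(O[Si](C(C)C)(C(C)C)C(C)C)c(O[Si](C(C)C)(C(C)C)C(C)C)c1 | intermediate
20 | dimethyl 2-[(2R,4E)-2-{6-[3,4-bis(triisopropylsilyloxy)phenyl]-2-methyl-4,6-dioxo-3-prenylhexan-2-yl}-5,9-dimethyldeca-4,8-dien-1-yl]-2-prenylpropanedioate | CC(C)=CCC/C(C)=C/C[C@@H](C(C)(C)C(CC=C(C)C)C(=O)CC(=O)c1ccc(O[Si](C(C)C)(C(C)C)C(C)C)c(O[Si](C(C)C)(C(C)C)C(C)C)c1)CC(CC=C(C)C)(C(=O)OC)C(=O)OC | intermediate
21 | methyl (1R,3R,5R)-3-{3-[3,4-bis(triisopropylsilyloxy)phenyl]-3-oxopropanoyl}-5-geranyl-4,4-dimethyl-2-oxo-1,3-diprenylcyclohexane-1-carboxylate | CC(C)=CCC/C(C)=C/C[C@@H]1C[C@](C(=O)OC)(CC=C(C)C)C(=O)[C@@](CC=C(C)C)(C(=O)CC(=O)c2ccc(O[Si](C(C)C)(C(C)C)C(C)C)c(O[Si](C(C)C)(C(C)C)C(C)C)c2)C1(C)C | intermediate (not isolated)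
22 | (1S,5S,7R)-3-[3,4-bis(triisopropylsilyloxy)benzoyl]-7-geranyl-4-hydroxy-8,8-dimethyl-1,5-diprenylbicyclo[3.3.1]non-3-ene-2,9-dione | CC(C)=CCC/C(C)=C/C[C@@H]1C[C@]2(CC=C(C)C)C(=O)[C@@](CC=C(C)C)(C(=O)C(C(=O)c3ccc(O[Si](C(C)C)(C(C)C)C(C)C)c(O[Si](C(C)C)(C(C)C)C(C)C)c3)=C2O)C1(C)C | intermediate
23 | oblongifolin B, (1S,5S,7R)-3-(3,4-dihydroxybenzoyl)-7-[(2E)-3,7-dimethylocta-2,6-dien-1-yl]-4-hydroxy-8,8-dimethyl-1,5-bis(3-methylbut-2-en-1-yl)bicyclo[3.3.1]non-3-ene-2,9-dione | CC(C)=CCC/C(C)=C/C[C@@H]1C[C@]2(CC=C(C)C)C(=O)[C@@](CC=C(C)C)(C(=O)C(C(=O)c3ccc(O)c(O)c3)=C2O)C1(C)C | target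

**Totals**

Total step count: 14. Longest linear sequence: 12 steps (steps 1 to 9 and 12 to 14; steps 10 and 11 make the aroyl chloride).

**Steps most likely to fail**

1. Step 13 (Proposed new method). The second deprotonation at the hindered methine C1–H may stay incomplete. The carbanion may attack the wrong diastereotopic ester group, so that the spectator ester ends up trans to the diketonate arm and ring A cannot close. The mono-cyclised intermediate may also be reopened by retro-Claisen attack of the lithium methoxide set free.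
Fallback (known chemistry, an Effenberger-type annulation of a cyclohexanone): it sets out from 12 and comes back at 22. Intramolecular alkylation of the methyl-side enolate of 12 (KOt-Bu, THF, 0 °C) would give the cyclohexanone (4S)-4-geranyl-3,3-dimethyl-2-prenylcyclohexan-1-one F1. Kinetic silylation (LiN(i-Pr)2, Me3SiCl) would give the trimethylsilyl enol ether F2. Malonyl dichloride, then KOH and BnEt3NCl, would acylate both α-carbons and give the bicyclic trione F3, with the C1 quaternary centre in place and the new bridge trans to geranyl. O-Methylation (Me2SO4, K2CO3) would give the vinylogous ester F4. Bridgehead lithiation and prenylation (LiN(i-Pr)2, then 9) would give the C5-prenylated enol ether F5. Lithiation at C3 (lithium 2,2,6,6-tetramethylpiperidide) and acylation with 19 would give the aroylated enol ether F6. Demethylation with LiCl in DMSO would return 22.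

2. Step 8. SN2 substitution at the β-branched primary iodide may be slow, and it may be overtaken by participation of the ketone oxygen (cyclic enol ether), by intramolecular enolate alkylation or by elimination.
Fallback (carbon–carbon bond by condensation at an aldehyde, with the ketone masked as a Weinreb amide): it sets out from 10 and comes back at 15. Aminolysis of 10 (AlMe3, MeNH(OMe)·HCl) would give the hydroxy Weinreb amide F7. Dess–Martin oxidation would give the aldehyde F8. Knoevenagel condensation with 13 (TiCl4, pyridine, THF, 0 °C) would give the alkylidene malonate F9. Conjugate reduction with LiBH(s-Bu)3 and trapping of the malonate enolate with 9 would give the prenylated malonate Weinreb amide F10. MeMgBr (THF, −20 → 0 °C) would convert the amide into the methyl ketone 15.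

3. Step 4. At this very hindered imide the hydride may attack the ring carbonyl of the oxazolidinone (endocyclic cleavage), or the methyl ester may be over-reduced.
Fallback (hydrolysis, then chemoselective reduction of an activated acid): it sets out from 6 and comes back at 8. LiOH/H2O2 (THF/H2O, 0 °C) would cleave the auxiliary to the half-ester acid F11. Isobutyl chloroformate and N-methylmorpholine would give the mixed carbonic anhydride F12. NaBH4 would reduce F12 to hydroxy ester 7, which lactonises to 8.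

**Further compounds**

F1 | step 13 | (4S)-4-geranyl-3,3-dimethyl-2-prenylcyclohexan-1-one (C-2 epimers) | CC(C)=CCC/C(C)=C/C[C@@H]1CCC(=O)C(CC=C(C)C)C1(C)C
F2 | step 13 | {[(4R)-4-geranyl-5,5-dimethyl-6-prenylcyclohex-1-en-1-yl]oxy}trimethylsilane | CC(C)=CCC/C(C)=C/C[C@@H]1CC=C(O[Si](C)(C)C)C(CC=C(C)C)C1(C)C
F3 | step 13 | (1R,5S,7R)-7-geranyl-4-hydroxy-8,8-dimethyl-1-prenylbicyclo[3.3.1]non-3-ene-2,9-dione | CC(C)=CCC/C(C)=C/C[C@@H]1C[C@@H]2C(=O)[C@@](CC=C(C)C)(C(=O)C=C2O)C1(C)C
F4 | step 13 | (1R,5S,7R)-7-geranyl-4-methoxy-8,8-dimethyl-1-prenylbicyclo[3.3.1]non-3-ene-2,9-dione | CC(C)=CCC/C(C)=C/C[C@@H]1C[C@@H]2C(=O)[C@@](CC=C(C)C)(C(=O)C=C2OC)C1(C)C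
F5 | step 13 | (1R,5S,7R)-7-geranyl-4-methoxy-8,8-dimethyl-1,5-diprenylbicyclo[3.3.1]non-3-ene-2,9-dione | CC(C)=CCC/C(C)=C/C[C@@H]1C[C@]2(CC=C(C)C)C(=O)[C@@](CC=C(C)C)(C(=O)C=C2OC)C1(C)C
F6 | step 13 | (1S,5S,7R)-3-[3,4-bis(triisopropylsilyloxy)benzoyl]-7-geranyl-4-methoxy-8,8-dimethyl-1,5-diprenylbicyclo[3.3.1]non-3-ene-2,9-dione | CC(C)=CCC/C(C)=C/C[C@@H]1C[C@]2(CC=C(C)C)C(=O)[C@@](CC=C(C)C)(C(=O)C(C(=O)c3ccc(O[Si](C(C)C)(C(C)C)C(C)C)c(O[Si](C(C)C)(C(C)C)C(C)C)c3)=C2OC)C1(C)C
F7 | step 8 | (4S,6E)-4-(hydroxymethyl)-N-methoxy-N,3,3,7,11-pentamethyl-2-prenyldodeca-6,10-dienamide | CC(C)=CCC/C(C)=C/C[C@@H](C(C)(C)C(CC=C(C)C)C(=O)N(C)OC)CO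
F8 | step 8 | (4S,6E)-4-formyl-N-methoxy-N,3,3,7,11-pentamethyl-2-prenyldodeca-6,10-dienamide | CC(C)=CCC/C(C)=C/C[C@@H](C(C)(C)C(CC=C(C)C)C(=O)N(C)OC)C=O
F9 | step 8 | dimethyl 2-[(2R,4E)-2-{4-[methoxy(methyl)amino]-2-methyl-4-oxo-3-prenylbutan-2-yl}-5,9-dimethyldeca-4,8-dien-1-ylidene]propanedioate | CC(C)=CCC/C(C)=C/C[C@@H](C(C)(C)C(CC=C(C)C)C(=O)N(C)OC)C=C(C(=O)OC)C(=O)OC
F10 | step 8 | dimethyl 2-[(2R,4E)-2-{4-[methoxy(methyl)amino]-2-methyl-4-oxo-3-prenylbutan-2-yl}-5,9-dimethyldeca-4,8-dien-1-yl]-2-prenylpropanedioate | CC(C)=CCC/C(C)=C/C[C@@H](C(C)(C)C(CC=C(C)C)C(=O)N(C)OC)CC(CC=C(C)C)(C(=O)OC)C(=O)OC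
F11 | step 4 | (2S,4E)-2-(4-methoxy-2-methyl-4-oxobutan-2-yl)-5,9-dimethyldeca-4,8-dienoic acid | CC(C)=CCC/C(C)=C/C[C@@H](C(C)(C)CC(=O)OC)C(=O)O
F12 | step 4 | mixed anhydride of F11 with isobutyl hydrogen carbonate | CC(C)=CCC/C(C)=C/C[C@@H](C(C)(C)CC(=O)OC)C(=O)OC(=O)OCC(C)C
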